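## Retrosynthetic overview

- The target is opened to a type A bicyclo[3.3.1]nonane-2,4,9-trione carrying Cl at C3: one radical–polar crossover cascade from the C3 radical closes the seven-membered ring of the homoadamantane, then the cyclopentane, and hydrates the final cation.
- That bicycle comes from a monocyclic dearomatised acylphloroglucinol by cation–enol closure of the lavandulyl isopropenyl carbon onto the benzoyl-bearing ring carbon.
- The monocycle comes from 2,4,6-trihydroxybenzophenone by chlorination, C-lavandulylation and dearomative geranylation/prenylation. The chlorine steers the alkylations, blocks C3 so that only the benzoyl carbon can cyclise, and later is the radical trigger.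
- (S)-Lavandulyl iodide comes from an Evans deconjugative α-prenylation of an N-senecioyl oxazolidinone; this is the only source of absolute configuration.
- Ring order: aromatic ring (bought) → six-membered carbocycle of the bicyclo[3.3.1] core → seven-membered ring → cyclopentane.

Assumptions and abbreviations:
- The target is exactly the stereoisomer of the given SMILES.
- Metal salts of numbered compounds and the radicals/cations inside one cascade are not numbered separately.
- geranyl = (2E)-3,7-dimethylocta-2,6-dien-1-yl; lavandulyl = 5-methyl-2-(prop-1-en-2-yl)hex-4-en-1-yl; prenyl = 3-methylbut-2-en-1-yl.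

## Route

Step 1
Reactants: 1 (S)-4-benzyloxazolidin-2-one; 2 3-methylbut-2-enoyl chloride
Product: 3 (S)-4-benzyl-3-(3-methylbut-2-enoyl)oxazolidin-2-one
Conditions: n-BuLi, THF, −78 °C; then 2, −78 → 0 °C
Reagents that add atoms: none
Why: N-acylation of the lithiated Evans oxazolidinone by the acid chloride (addition–elimination); no new stereocentre.

Step 2
Reactants: 3 (S)-4-benzyl-3-(3-methylbut-2-enoyl)oxazolidin-2-one; 4 prenyl bromide (1-bromo-3-methylbut-2-ene)
Product: 5 (S)-4-benzyl-3-[(2S)-5-methyl-2-(prop-1-en-2-yl)hex-4-enoyl]oxazolidin-2-one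
Conditions: NaHMDS, THF, −78 °C; then 4, −78 → −40 °C
Reagents that add atoms: none
Why: Evans asymmetric deconjugative α-alkylation: γ-deprotonation gives the chelated (Z)-dienolate, which is prenylated at the α-carbon on the face opposite the benzyl group, setting the lavandulyl stereocentre (2S).

Step 3
Reactants: 5 (S)-4-benzyl-3-[(2S)-5-methyl-2-(prop-1-en-2-yl)hex-4-enoyl]oxazolidin-2-one
Product: 6 (S)-lavandulol [(2S)-5-methyl-2-(prop-1-en-2-yl)hex-4-en-1-ol]
Conditions: LiBH4, Et2O–MeOH, 0 °C
Reagents that add atoms: none
Why: Reductive cleavage of the Evans imide to the primary alcohol; the alkenes are untouched and the α-stereocentre is retained.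

Step 4
Reactants: 6 (S)-lavandulol
Product: 7 (S)-lavandulyl iodide [(3S)-3-(iodomethyl)-2,6-dimethylhepta-1,5-diene]
Conditions: I2, PPh3, imidazole, CH2Cl2, 0 °C → rt
Reagents that add atoms: iodine, II
Why: Appel-type iodination (SN2 at the primary CH2); the neighbouring stereocentre is not involved.

Step 5
Reactants: 8 2,4,6-trihydroxybenzophenone
Product: 9 (3-chloro-2,4,6-trihydroxyphenyl)(phenyl)methanone
Conditions: NCS (1.0 equiv), MeCN, 0 °C
Reagents that add atoms: N-chlorosuccinimide, O=C1CCC(=O)N1Cl
Why: Electrophilic aromatic chlorination of the very electron-rich ring at one of its two equivalent free positions; one equivalent keeps it at the monochloride.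

Step 6
Reactants: 9 (3-chloro-2,4,6-trihydroxyphenyl)(phenyl)methanone; 7 (S)-lavandulyl iodide
Product: 10 {3-chloro-2,4,6-trihydroxy-5-[(2R)-lavandulyl]phenyl}(phenyl)methanone
Conditions: NaH (1.1 equiv), toluene, 0 → 80 °C
Reagents that add atoms: none
Why: C-alkylation (SN2) of the sodium phenoxide in a non-polar medium at the only free ring CH; the stereocentre is untouched (its descriptor becomes R only because CH2–aryl ranks below isopropenyl).

Step 7
Reactants: 10 {3-chloro-2,4,6-trihydroxy-5-[(2R)-lavandulyl]phenyl}(phenyl)methanone; 11 geranyl bromide [(2E)-1-bromo-3,7-dimethylocta-2,6-diene]; 4 prenyl bromide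
Product: 13 (4S)-2-benzoyl-6-chloro-4-geranyl-3-hydroxy-4-[(2R)-lavandulyl]-6-prenylcyclohex-2-ene-1,5-dione (both C6 epimers), via geranylated dienone 12 (not isolated)
Conditions: NaH (1.1 equiv), toluene–THF, 0 °C, then 11, rt; then NaH (1.1 equiv), 4, rt
Reagents that add atoms: none
Why: Two alkylative dearomatisations (SN2 C-allylation of the phloroglucinol anion): geranyl bromide attacks the alkyl-bearing carbon (more nucleophilic than the C–Cl and C–benzoyl carbons), then prenyl bromide attacks the chlorinated enol carbon; C4 forms without control (about 1:1, only the 4S half leads on and the 4R half is removed after step 8), and the C6 centre is erased in step 9.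

Step 8
Reactants: 13 (4S)-2-benzoyl-6-chloro-4-geranyl-3-hydroxy-4-[(2R)-lavandulyl]-6-prenylcyclohex-2-ene-1,5-dione
Product: 14 (1S,5S,7R)-1-benzoyl-3-chloro-5-geranyl-8,8-dimethyl-3,7-diprenylbicyclo[3.3.1]nonane-2,4,9-trione (both C3 epimers; C7 prenyl endo)
Conditions: [Co(II)(salen-tBu4)] (5 mol %), N-fluoro-2,4,6-trimethylpyridinium BF4 (1.3 equiv), PhSiH3 (1.3 equiv), PhCF3, 0 °C → rt
Reagents that add atoms: none
Why: Proposed new method: Co–H hydrogen-atom transfer selects the only 1,1-disubstituted alkene (isopropenyl) over the four trisubstituted ones, the tertiary radical is oxidised at cobalt to a cation equivalent, and this is captured from below the ring by the benzoyl-bearing enol carbon C2, the only ring carbon still nucleophilic because C6 is quaternary (without the chlorine the alkyl-bearing carbon would react and give the type B skeleton); the closest known reactions are Co(salen) MHAT radical–polar crossover hydrofunctionalisations and polyene cyclisations started at isopropenyl groups and the acid-mediated cation–enol cyclisation of dearomatised acylphloroglucinols that joins two quaternary carbons; the new bridgehead C1 can only form cis to the C5–C6 bond, and in the 4S series the fixed lavandulyl centre then places the C7 prenyl group endo (the 4R series gives the C7-exo isomer, removed here by chromatography).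

Step 9
Reactants: 14 (1S,5S,7R)-1-benzoyl-3-chloro-5-geranyl-8,8-dimethyl-3,7-diprenylbicyclo[3.3.1]nonane-2,4,9-trione
Product: 15 CNP0164095.1 (caged homoadamantane trione with fused cyclopentane carrying the 2-hydroxypropan-2-yl group; configuration as in the given SMILES)
Conditions: fac-Ir(ppy)3 (1 mol %), 2,6-lutidine (1.5 equiv), acetone–H2O 4:1, 450 nm LEDs, rt, degassed
Reagents that add atoms: water, O
Why: Visible-light photoredox radical–polar crossover cascade (atom-transfer-type radical cyclisation): excited Ir(III) reduces the C3–Cl bond to the same C3 radical that enol oxidation gives in the proposed biosynthesis; it adds 7-exo-trig to the inner carbon of the endo C7 prenyl group (the only reachable alkene) with the new CMe2 radical turned away from the C8 gem-dimethyl group; that radical closes 5-exo-trig onto the C3 prenyl group to a cis-fused cyclopentane with the side chain on the face anti to the C7 methylene bridge; Ir(IV) oxidises the last tertiary radical to a cation that water traps; both C3 epimers converge.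

## Compound list

1 | (S)-4-benzyloxazolidin-2-one | O=C1N[C@@H](Cc2ccccc2)CO1 | starting material
2 | 3-methylbut-2-enoyl chloride | CC(C)=CC(=O)Cl | starting material
3 | (S)-4-benzyl-3-(3-methylbut-2-enoyl)oxazolidin-2-one | CC(C)=CC(=O)N1[C@@H](Cc2ccccc2)COC1=O | intermediate
4 | prenyl bromide (1-bromo-3-methylbut-2-ene) | CC(C)=CCBr | starting material
5 | (S)-4-benzyl-3-[(2S)-5-methyl-2-(prop-1-en-2-yl)hex-4-enoyl]oxazolidin-2-one | CC(C)=CC[C@@H](C(C)=C)C(=O)N1[C@@H](Cc2ccccc2)COC1=O | intermediate
6 | (S)-lavandulol, (2S)-5-methyl-2-(prop-1-en-2-yl)hex-4-en-1-ol | CC(C)=CC[C@@H](C(C)=C)CO | intermediate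
7 | (S)-lavandulyl iodide, (3S)-3-(iodomethyl)-2,6-dimethylhepta-1,5-diene | CC(C)=CC[C@@H](C(C)=C)CI | intermediate
8 | 2,4,6-trihydroxybenzophenone | O=C(c1ccccc1)c1c(O)cc(O)cc1O | starting material
9 | (3-chloro-2,4,6-trihydroxyphenyl)(phenyl)methanone | O=C(c1ccccc1)c1c(O)cc(O)c(Cl)c1O | intermediate
10 | {3-chloro-2,4,6-trihydroxy-5-[(2R)-lavandulyl]phenyl}(phenyl)methanone | O=C(c1ccccc1)c1c(O)c(Cl)c(O)c(C[C@H](C(C)=C)CC=C(C)C)c1O | intermediate
11 | geranyl bromide, (2E)-1-bromo-3,7-dimethylocta-2,6-diene | CC(C)=CCC/C(C)=C/CBr | starting material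
12 | (4S)-2-benzoyl-6-chloro-4-geranyl-3,5-dihydroxy-4-[(2R)-lavandulyl]cyclohexa-2,5-dien-1-one (not isolated) | CC(C)=CCC/C(C)=C/C[C@@]1(C[C@H](C(C)=C)CC=C(C)C)C(O)=C(Cl)C(=O)C(C(=O)c2ccccc2)=C1O | intermediate
13 | (4S)-2-benzoyl-6-chloro-4-geranyl-3-hydroxy-4-[(2R)-lavandulyl]-6-prenylcyclohex-2-ene-1,5-dione, both C6 epimers | CC(C)=CCC/C(C)=C/C[C@@]1(C[C@H](C(C)=C)CC=C(C)C)C(=O)C(Cl)(CC=C(C)C)C(=O)C(C(=O)c2ccccc2)=C1O | intermediate
14 | (1S,5S,7R)-1-benzoyl-3-chloro-5-geranyl-8,8-dimethyl-3,7-diprenylbicyclo[3.3.1]nonane-2,4,9-trione, both C3 epimers, C7 prenyl endo | CC(C)=CCC/C(C)=C/C[C@@]12C[C@@H](CC=C(C)C)C(C)(C)[C@](C(=O)c3ccccc3)(C2=O)C(=O)C(Cl)(CC=C(C)C)C1=O | intermediate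
15 | CNP0164095.1; geranyl-bearing carbon R, cage CH next to the gem-dimethyl bridge R, ring-fusion CH S, CH bearing 2-hydroxypropan-2-yl R, ring-fusion quaternary carbon S, benzoyl-bearing carbon S | CC(C)=CCC/C(C)=C/C[C@@]12C[C@H]3C[C@H]4C(C)(C)[C@H](C(C)(C)O)C[C@]4(C1=O)C(=O)[C@@](C(=O)c1ccccc1)(C2=O)C3(C)C | target

## Step count and risks

Total steps: 9. Longest linear sequence: 8 (steps 1, 2, 3, 4, 6, 7, 8, 9).

Most likely to fail, in order: step 8, step 9, step 7.

Step 8 (the enol may capture the cation at oxygen to give a pyran, or the cobalt system may attack the C–Cl bond). The fallback sets out from 13 and replaces the one-step radical–polar crossover by a stepwise ionic closure. Cobalt-catalysed HAT hydrochlorination (TsCl, PhSiH3, EtOH) adds HCl across the isopropenyl group only and gives the tertiary chloride F2. Silylation (TMSOTf, Et3N, CH2Cl2, −78 °C) gives the trimethylsilyl enol ether F3, in which oxygen can no longer compete. ZnCl2 (or AgOTf with 2,6-di-tert-butylpyridine) in CH2Cl2 then ionises the tertiary chloride, and Reetz-type tert-alkylation of the silyl enol ether at carbon closes the ring. The route is rejoined at 14.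

Step 9 (the C3 radical may be reduced to C–H, or the cascade may end as alkene or tertiary chloride instead of alcohol). The fallback sets out from 14 and switches to the oxidative manifold. Zn dust in AcOH–THF removes the chlorine and gives the enolised type A β-diketone F4. Mn(OAc)3·2H2O in AcOH under O2 oxidises the enol to the same C3 radical; the cascade runs as before and the last radical is trapped by O2 to give the hydroperoxide F5. PPh3 reduces F5 to the alcohol, rejoining the route at 15.

Step 7 (O-allylation instead of C-allylation, and no control at C4). The fallback sets out from 10 and replaces SN2 allylation by a palladium π-allyl (Tsuji–Trost) dearomatisation. Geraniol and methyl chloroformate (pyridine, CH2Cl2) give geranyl methyl carbonate F1. Compound 10 and F1 with Pd2(dba)3 and a Trost DACH-phenyl ligand (both antipodes screened so that the catalyst, not chance, decides C4) give 12, now isolated. Prenylation of 12 (NaH, 4, toluene) rejoins the route at 13.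

## Further compounds

F1 | step 7 | geranyl methyl carbonate | CC(C)=CCC/C(C)=C/COC(=O)OC
F2 | step 8 | tertiary chloride, 13 with the isopropenyl group as 2-chloropropan-2-yl | CC(C)=CCC/C(C)=C/C[C@@]1(C[C@H](C(C)(C)Cl)CC=C(C)C)C(=O)C(Cl)(CC=C(C)C)C(=O)C(C(=O)c2ccccc2)=C1O
F3 | step 8 | trimethylsilyl enol ether of F2 | CC(C)=CCC/C(C)=C/C[C@@]1(C[C@H](C(C)(C)Cl)CC=C(C)C)C(=O)C(Cl)(CC=C(C)C)C(=O)C(C(=O)c2ccccc2)=C1O[Si](C)(C)C
F4 | step 9 | enolised type A β-diketone, 14 without chlorine (1R,5R,7R by CIP, same spatial arrangement as 14) | CC(C)=CCC/C(C)=C/C[C@@]12C[C@@H](CC=C(C)C)C(C)(C)[C@](C(=O)c3ccccc3)(C2=O)C(=O)C(CC=C(C)C)=C1O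
F5 | step 9 | hydroperoxide, 15 with OOH in place of OH | CC(C)=CCC/C(C)=C/C[C@@]12C[C@H]3C[C@H]4C(C)(C)[C@H](C(C)(C)OO)C[C@]4(C1=O)C(=O)[C@@](C(=O)c1ccccc1)(C2=O)C3(C)C
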